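(The constants used here belong to no real substance; the flask was simulated.)

One mole of Q cost one mole of X and one mole of Z, so I kept my books in moles.

    Z + D ⇌ Z.D (K1 = 18 M⁻¹, k1 = 850 M⁻¹ min⁻¹)
    X + Z.D → X.Z.D (k2 = 18 M⁻¹ min⁻¹)
    X.Z.D ⇌ L (K3 = 48, k3 = 2.4 min⁻¹)
    L ⇌ D + Q (K4 = 0.11 M, k4 = 2.0 min⁻¹)

| setting | north-east | west | north-west |
|---|---|---|---|
| X | 0.11 M | 0.11 M | 0.11 M |
| Z | 0.100 M | 0.260 M | 0.650 M |
| D | 70 µM | 70 µM | 70 µM |
| time | 2.5 d | 2.5 d | 2.5 d |

1. which of these there is most of at the end, counted by the X in it, north-east (X.Z.D / Q / L / X)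
2. which of these there is most of at the end, counted by the X in it, west (X.Z.D / Q / L / X)
3. which of these there is most of at the end, counted by the X in it, north-west (X.Z.D / Q / L / X)
4. amount of the one of these that there is most of at the end, in percent of the X charged, north-east
5. amount of the one of these that there is most of at the end, in percent of the X charged, west
6. amount of the one of these that there is most of at the end, in percent of the X charged, north-west

1. The catalyst charge was 0.0636% of X, so I neglected what it held. Dividing the rate of loss of Z by the rate of loss of X then gave one, and time dropped out.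

2. I carried the exchange rate e, the percent of its own charge of Z spent for each percent of charged X turned into Q. In north-east e = 1.10, so Z left = 1 − eQ, with Q as a fraction of the X charged.

3. This balance put Z at zero at Q = 90.9%. That was the level of the north-east curve, and Z was its limiting reagent. In west and north-west, Z exceeded X, so their level was the whole charge of X. I drew north-east by hand and stopped there.

4. In north-east, Z.D fell back at 47.2 min⁻¹, faster than it went on at 1.98 min⁻¹, so I held step 1 in balance. I set a = 18 M⁻¹·[Z] and b = 18 M⁻¹ min⁻¹·[X]·0.917 min. The rate of making Q was then v = 18 M⁻¹ min⁻¹·[X]·a·70 µM/(1 + a + ab + [Q]/0.11 M).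

5. The slope at the start in north-east was 4.11 × 10⁻⁵ M min⁻¹. Kept straight, that line reached Z's charge at 1.69 d, sooner than 2.5 d, so the curve had to bend within the run.

6. Where Q crossed X, at 0.0550 M each, v was 1.84 × 10⁻⁵ M min⁻¹. At the knee, with Z at 0.0200 M, v was 6.01 × 10⁻⁶ M min⁻¹.

7. Between landmarks I let v fall in a straight line with [Q], which made each leg an exponential with rate constant r, the fall of v per unit of [Q]. The first leg had r = 4.12 × 10⁻⁴ min⁻¹, so the crossing came at ln(ratio of the two rates)/r = 1.35 d. The second leg had r = 4.97 × 10⁻⁴ min⁻¹, which put Q at 68.9% at 2.5 d, with Z left at 24.2%.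

The forecast named Q, Q and Q for the three flasks, with 68.7% (66% to 71%), 86.5% (84.5% to 88.5%) and 91.4% (89.5% to 93%), noting for north-east “Z is limiting, so Q cannot exceed 91%”.

Every flask ended with more Q than X: 68.8% in north-east, 86.5% in west and 91.5% in north-west. In north-east at 0.785 d, Z.D fell back 36 times faster than it went on to X.Z.D, and the end there held 18.1% of the catalyst as Z.D. Through e, that north-east Q leaves 24.4% of Z, and 24% stood unbound. In the neighbour of north-east charged with 0.028 M of X, e is 0.280, so its 90.0% of Q leaves 74.8% of Z, and 75% stood unbound.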